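**Strategy.** The furanone enol ether C2=C3–O–C10 is treated as the olefinated form of an ester of the tertiary C10 oxygen. The route therefore builds a nine-membered lactone (O10–C3(=O)–C4=C5–C6–C7–C8–C9–C10), fused at C6/C7 to the α-methylene γ-lactone and carrying the keto phosphorane C1(=O)–C2H=PPh3 on C10. One intramolecular ester Wittig reaction then joins C2 to C3: it closes the furanone ring and, in the same event, converts the lactone into the ten-membered carbocycle C1–C10, creating no stereocentre. In the precursor O8, O9 and O15 are TBS, PMB and TBDPS ethers, and C2 enters as an alkyne carbon, so the bromoketone is made without enolate chemistry.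

Key step: step 22

Remark: germacrane numbering (C1–C15) is used for all intermediates; O9 is a PMB ether because it must chelate magnesium when C10 is created, and the Baylis–Hillman adduct 20 is carried on as both C7 epimers because C7 becomes sp2 in step 15.

**Route**

Step 1
Reactants: 1 but-2-yne-1,4-diol
Product: 2 4-[(tert-butyldiphenylsilyl)oxy]but-2-yn-1-ol
Conditions: TBDPSCl (0.33 equiv), imidazole, DMF, 0 °C → rt
Reagents that add atoms: tert-butyl(chloro)diphenylsilane, CC(C)(C)[Si](Cl)(c1ccccc1)c1ccccc1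
Why: Silylation of a symmetrical diol used in excess should give essentially only the mono ether, and the surplus diol is removed with water.

Step 2
Reactants: 2 4-[(tert-butyldiphenylsilyl)oxy]but-2-yn-1-ol
Product: 3 (2Z)-4-[(tert-butyldiphenylsilyl)oxy]-3-iodobut-2-en-1-ol
Conditions: NaAlH2(OCH2CH2OMe)2, THF, 0 °C → rt; then I2, −78 → 0 °C
Reagents that add atoms: iodine, II
Why: Hydroxyl-directed trans-hydroalumination of the propargylic alcohol places aluminium on C4 in a five-membered alanate, and iodinolysis with retention gives the iodide with iodine cis to C6, which fixes the C4=C5 geometry.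

Step 3
Reactants: 3 (2Z)-4-[(tert-butyldiphenylsilyl)oxy]-3-iodobut-2-en-1-ol
Product: 4 (2Z)-4-[(tert-butyldimethylsilyl)oxy]-1-[(tert-butyldiphenylsilyl)oxy]-2-iodobut-2-ene
Conditions: TBSCl, imidazole, CH2Cl2, rt
Reagents that add atoms: tert-butyl(chloro)dimethylsilane, CC(C)(C)[Si](C)(C)Cl
Why: Standard silylation of a primary allylic alcohol.

Step 4
Reactants: 4 (2Z)-4-[(tert-butyldimethylsilyl)oxy]-1-[(tert-butyldiphenylsilyl)oxy]-2-iodobut-2-ene
Product: 5 methyl (2Z)-4-[(tert-butyldimethylsilyl)oxy]-2-{[(tert-butyldiphenylsilyl)oxy]methyl}but-2-enoate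
Conditions: Pd(OAc)2 (5 mol %), PPh3 (10 mol %), CO (1 atm), MeOH, Et3N, DMF, 50 °C
Reagents that add atoms: carbon monoxide, [C-]#[O+]; methanol, CO
Why: Palladium-catalysed alkoxycarbonylation of an alkenyl iodide (oxidative addition to zerovalent palladium formed in situ, CO insertion, methanolysis) proceeds with retention, so C3 ends up cis to C6.

Step 5
Reactants: 5 methyl (2Z)-4-[(tert-butyldimethylsilyl)oxy]-2-{[(tert-butyldiphenylsilyl)oxy]methyl}but-2-enoate
Product: 6 (2Z)-4-[(tert-butyldimethylsilyl)oxy]-2-{[(tert-butyldiphenylsilyl)oxy]methyl}but-2-enoic acid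
Conditions: LiOH, THF/MeOH/H2O, 0 °C → rt; then 1 M HCl to pH 4, 0 °C
Reagents that add atoms: lithium hydroxide, [Li+].[OH-]
Why: Saponification of the methyl ester; the silyl ethers and the alkene geometry should survive cold aqueous base.

Step 6
Reactants: 7 diethyl L-(+)-tartrate
Product: 9 diethyl (2R,3R)-2-hydroxy-3-[(4-methoxybenzyl)oxy]butanedioate, via stannylene acetal 8 (not isolated)
Conditions: Bu2SnO, PhMe, reflux (−H2O); then PMBCl, Bu4NI (cat.), 90 °C
Reagents that add atoms: 4-methoxybenzyl chloride, COc1ccc(CCl)cc1; dibutyltin oxide, CCCC[Sn](=O)CCCC (only in intermediate 8)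
Why: Stannylene-acetal activation raises the nucleophilicity of one oxygen and, after one alkylation, the tin stays on the other oxygen, so the C2-symmetric diol is mono-protected.

Step 7
Reactants: 9 diethyl (2R,3R)-2-hydroxy-3-[(4-methoxybenzyl)oxy]butanedioate
Product: 10 ethyl (2R,3S)-3,4-dihydroxy-2-[(4-methoxybenzyl)oxy]butanoate
Conditions: BH3·SMe2, NaBH4 (5 mol %), THF, rt; MeOH quench
Reagents that add atoms: none
Why: Hydroxyl-directed borane reduction of an α-hydroxy ester goes through a cyclic alkoxyborane and reduces only the ester next to the free hydroxyl, leaving the ester next to the PMB ether.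

Step 8
Reactants: 10 ethyl (2R,3S)-3,4-dihydroxy-2-[(4-methoxybenzyl)oxy]butanoate
Product: 11 ethyl (2R,3S)-3-hydroxy-2-[(4-methoxybenzyl)oxy]-4-[(triethylsilyl)oxy]butanoate
Conditions: TESCl (1.05 equiv), imidazole, CH2Cl2, −40 °C
Reagents that add atoms: chlorotriethylsilane, CC[Si](Cl)(CC)CC
Why: Selective silylation of the primary hydroxyl of a 1,2-diol at low temperature.

Step 9
Reactants: 11 ethyl (2R,3S)-3-hydroxy-2-[(4-methoxybenzyl)oxy]-4-[(triethylsilyl)oxy]butanoate
Product: 12 ethyl (2R,3S)-3-[(tert-butyldimethylsilyl)oxy]-2-[(4-methoxybenzyl)oxy]-4-[(triethylsilyl)oxy]butanoate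
Conditions: TBSOTf, 2,6-lutidine, CH2Cl2, −78 → 0 °C
Reagents that add atoms: tert-butyldimethylsilyl triflate, CC(C)(C)[Si](C)(C)OS(=O)(=O)C(F)(F)F
Why: Silyl triflate with a hindered base silylates the remaining secondary hydroxyl.

Step 10
Reactants: 12 ethyl (2R,3S)-3-[(tert-butyldimethylsilyl)oxy]-2-[(4-methoxybenzyl)oxy]-4-[(triethylsilyl)oxy]butanoate
Product: 14 (3R,4S)-4-[(tert-butyldimethylsilyl)oxy]-3-[(4-methoxybenzyl)oxy]-5-[(triethylsilyl)oxy]pentan-2-one, via Weinreb amide 13 (not isolated)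
Conditions: MeNH(OMe)·HCl, iPrMgCl, THF, −20 °C; then MeMgBr, −20 → 0 °C; aq. NH4Cl
Reagents that add atoms: methylmagnesium bromide, C[Mg]Br; N,O-dimethylhydroxylamine hydrochloride, CNOC.Cl (only in intermediate 13)
Why: One-pot Weinreb ketone synthesis: the magnesium amide converts the ester into the N-methoxy-N-methylamide, and the methyl Grignard reagent adds once because the chelated tetrahedral intermediate survives until work-up.

Step 11
Reactants: 14 (3R,4S)-4-[(tert-butyldimethylsilyl)oxy]-3-[(4-methoxybenzyl)oxy]-5-[(triethylsilyl)oxy]pentan-2-one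
Product: 15 (3R,4R,5S)-5-[(tert-butyldimethylsilyl)oxy]-4-[(4-methoxybenzyl)oxy]-3-methyl-6-[(triethylsilyl)oxy]hex-1-yn-3-ol
Conditions: HC≡CMgBr (3 equiv), THF, −78 → −20 °C
Reagents that add atoms: ethynylmagnesium bromide, C#C[Mg]Br
Why: Chelation-controlled Grignard addition (Cram chelate): magnesium bridges the ketone oxygen and the α-PMB ether oxygen, so the alkynyl group adds to the face opposite the C8 branch and sets C10 with O10 syn to O9, as in the target.

Step 12
Reactants: 15 (3R,4R,5S)-5-[(tert-butyldimethylsilyl)oxy]-4-[(4-methoxybenzyl)oxy]-3-methyl-6-[(triethylsilyl)oxy]hex-1-yn-3-ol; 6 (2Z)-4-[(tert-butyldimethylsilyl)oxy]-2-{[(tert-butyldiphenylsilyl)oxy]methyl}but-2-enoic acid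
Product: 17 tertiary ester of 15 at O10 with acid 6 (O7 TES; O8 TBS; O9 PMB; C6-O TBS; O15 TBDPS; 4Z), via mixed anhydride 16 (not isolated)
Conditions: 6 (1.5 equiv), 2,4,6-Cl3C6H2COCl, Et3N, THF, 0 °C → rt; then 15, DMAP (2 equiv), PhMe, rt → 60 °C
Reagents that add atoms: 2,4,6-trichlorobenzoyl chloride, O=C(Cl)c1c(Cl)cc(Cl)cc1Cl (only in intermediate 16)
Why: Yamaguchi esterification: DMAP transfers the acyl group of the mixed anhydride to the tertiary propargylic alcohol, whose small ethynyl group keeps the carbinol accessible.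

Step 13
Reactants: 17 tertiary ester of 15 at O10 with acid 6
Product: 18 C7 aldehyde of 17 (CH2OTES oxidised to CHO)
Conditions: (COCl)2, DMSO, CH2Cl2, −78 → −40 °C; Et3N, → 0 °C
Reagents that add atoms: none
Why: Direct Swern oxidation of a primary triethylsilyl ether: the chlorosulfonium salt cleaves the unhindered TES ether and oxidises it in the same flask, while TBS and TBDPS ethers are inert.

Step 14
Reactants: 18 C7 aldehyde of 17; 19 methyl acrylate
Product: 20 Baylis–Hillman adduct of 18 (C7 carbinol bearing the methyl acrylate unit C11–C13; both C7 epimers)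
Conditions: 19 (excess, neat), DABCO (1 equiv), rt, several days
Reagents that add atoms: none
Why: Morita–Baylis–Hillman reaction of an activated α-silyloxy aldehyde; the C7 carbinol forms unselectively, which does not matter because step 15 erases it.

Step 15
Reactants: 20 Baylis–Hillman adduct of 18
Product: 21 (Z)-allylic bromide (C13H2Br–C11(CO2Me)=C7H–C8)
Conditions: NBS, Me2S, CH2Cl2, −20 °C → rt
Reagents that add atoms: N-bromosuccinimide, O=C1CCC(=O)N1Br
Why: Corey–Kim-type bromination with allylic transposition: bromide displaces the alkoxysulfonium group in the SN2′ sense and gives the thermodynamically preferred (2Z)-2-(bromomethyl)enoate.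

Step 16
Reactants: 21 (Z)-allylic bromide
Product: 22 C6 allylic alcohol of 21
Conditions: HF·pyridine, pyridine, THF, 0 °C
Reagents that add atoms: none
Why: Selective desilylation: buffered HF·pyridine removes the primary allylic TBS ether much faster than the secondary TBS or the TBDPS ether, and the hindered tertiary ester should resist translactonisation if 22 is used at once.

Step 17
Reactants: 22 C6 allylic alcohol of 21
Product: 23 Z-enal bromide (C6 aldehyde cis to the C3 ester)
Conditions: Dess–Martin periodinane, NaHCO3, CH2Cl2, 0 °C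
Reagents that add atoms: none
Why: Buffered Dess–Martin oxidation gives the enal under neutral conditions that should preserve the Z geometry and the allylic bromide.

Step 18
Reactants: 23 Z-enal bromide
Product: 25 nine-membered lactone fused to the α-methylene γ-lactone with C10 ethynyl (O8 TBS; O9 PMB; O15 TBDPS), via hydroxy ester 24 (not isolated)
Conditions: CrCl2 (10 equiv), THF, 0.002 M (slow addition of 23), rt; aq. NH4Cl
Reagents that add atoms: none
Why: Intramolecular Nozaki–Hiyama allylation (the reaction type used for macrocyclic Barbier closures of germacranolides): divalent chromium converts the bromide into an allylchromium species that adds through C7 to the aldehyde C6, and the chromium alkoxide acylates on the C12 ester; the anti mode normal for γ-substituted allylchromium reagents (chair-like transition state) should give the 6,7-trans lactone, and the C8 centre, with its C–H bond held in the allyl plane by allylic strain, should direct C6 to the C7 face that gives 6R,7S.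

Step 19
Reactants: 25 nine-membered lactone with C10 ethynyl
Product: 26 bromoalkyne of 25
Conditions: NBS, AgNO3 (10 mol %), acetone, rt
Reagents that add atoms: N-bromosuccinimide, O=C1CCC(=O)N1Br
Why: Silver-catalysed bromination of a terminal alkyne through the silver acetylide leaves alkenes and the PMB ether untouched.

Step 20
Reactants: 26 bromoalkyne of 25
Product: 27 bromomethyl ketone (C1 ketone; C2 bromide)
Conditions: (Ph3P)AuNTf2 (5 mol %), 1,4-dioxane/H2O, rt
Reagents that add atoms: water, O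
Why: Gold-catalysed hydration of a haloalkyne with neighbouring-group assistance: the lactone carbonyl oxygen adds 5-exo-dig to the alkyne activated by monovalent gold and water opens the dioxolenium ion, which returns the ester on O10 and puts the ketone on C1 and bromine on C2 without any enolate.

Step 21
Reactants: 27 bromomethyl ketone
Product: 29 nine-membered lactone keto ylide (C1(=O)–C2H=PPh3), via phosphonium bromide 28 (not isolated)
Conditions: PPh3 (1.05 equiv), CH2Cl2, rt; then aq. Na2CO3, 0 °C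
Reagents that add atoms: triphenylphosphine, c1ccc(cc1)P(c1ccccc1)c1ccccc1
Why: SN2 displacement of the primary α-bromoketone and deprotonation of the acidic phosphonium salt give an isolable stabilised ylide; phosphine adds to the α-methylene lactone only reversibly.

Step 22
Reactants: 29 nine-membered lactone keto ylide
Product: 30 protected furanone core (O8 TBS; O9 PMB; O15 TBDPS)
Conditions: PhMe (0.005 M), BHT (trace), 110 °C
Reagents that add atoms: none
Why: On heating, the ylide carbon C2 adds to the lactone carbonyl C3 through the five-atom array C2–C1–C10–O–C3, and the oxaphosphetane collapses with loss of Ph3PO to leave the enol ether C2=C3; this is the intramolecular Wittig olefination of an ester carbonyl by which α-acyloxy ketone phosphoranes give 3(2H)-furanones. The furanone closes 5-exo-trig at C3, and the ten-membered carbocycle C1–C10 results from the same bond (formally 10-exo-trig), because C3 is already tied to C10 through the ring oxygen, so the lactone is transposed and no large ring has to close against entropy. No stereocentre is formed; C6–C9 are remote from the reacting atoms and C10 is quaternary, so nothing can epimerise. The step needs chemoselectivity for C3 over the γ-lactone carbonyl C12 and the conjugate acceptors C13 and C5, and distance secures it: only C3 is within reach of C2 through a five-membered transition state, the others would need seven- or eight-membered ones. High dilution and a radical inhibitor should suppress intermolecular reactions of the ylide and polymerisation of the α-methylene lactone.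

Step 23
Reactants: 30 protected furanone core
Product: 31 C9 alcohol (O8 TBS; O15 TBDPS)
Conditions: DDQ, CH2Cl2/pH 7 buffer, 0 °C → rt
Reagents that add atoms: none
Why: Oxidative PMB cleavage: DDQ abstracts hydride from the electron-rich benzyl ether and water hydrolyses the oxocarbenium ion, leaving silyl ethers, furanone and lactone.

Step 24
Reactants: 31 C9 alcohol
Product: 33 C9 angelate (O8 TBS; O15 TBDPS), via angelic mixed anhydride 32 (not isolated)
Conditions: angelic acid, 2,4,6-Cl3C6H2COCl, Et3N, PhMe, rt; then 31, 75 °C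
Reagents that add atoms: angelic acid, C/C=C(/C)C(O)=O; 2,4,6-trichlorobenzoyl chloride, O=C(Cl)c1c(Cl)cc(Cl)cc1Cl (only in intermediate 32)
Why: Yamaguchi esterification without DMAP acylates the hindered C9 hydroxyl while keeping the Z geometry of the angelate, and at this stage there is no free vicinal hydroxyl that could cause acyl migration.

Step 25
Reactants: 33 C9 angelate
Product: 34 C8 alcohol (C9 angelate; O15 TBDPS)
Conditions: HF·pyridine, pyridine, THF, 0 °C → rt
Reagents that add atoms: none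
Why: Selective desilylation: the secondary TBS ether is cleaved while the primary TBDPS ether, far more stable to acidic fluoride, should be retained.

Step 26
Reactants: 34 C8 alcohol
Product: 35 C8 methacrylate C9 angelate O15 TBDPS ether
Conditions: methacrylic anhydride, Et3N, DMAP (cat.), CH2Cl2, 0 °C
Reagents that add atoms: methacrylic anhydride, CC(=C)C(=O)OC(=O)C(C)=C
Why: DMAP-catalysed acylation of the unhindered secondary alcohol is fast at 0 °C and should outrun migration of the neighbouring angelate.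

Step 27
Reactants: 35 C8 methacrylate C9 angelate O15 TBDPS ether
Product: 36 target (6R,7S,8S,9R,10S; 4Z; angelate Z)
Conditions: HF·pyridine (excess), THF, rt
Reagents that add atoms: none
Why: Fluoride-mediated desilylation under acidic, non-nucleophilic conditions removes the primary TBDPS ether without harming the two unsaturated esters, the α-methylene lactone or the furanone.

**Compound list**

1 | but-2-yne-1,4-diol | OCC#CCO | starting material
2 | 4-[(tert-butyldiphenylsilyl)oxy]but-2-yn-1-ol | OCC#CCO[Si](c1ccccc1)(c1ccccc1)C(C)(C)C | intermediate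
3 | (2Z)-4-[(tert-butyldiphenylsilyl)oxy]-3-iodobut-2-en-1-ol | OC/C=C(\I)CO[Si](c1ccccc1)(c1ccccc1)C(C)(C)C | intermediate
4 | (2Z)-4-[(tert-butyldimethylsilyl)oxy]-1-[(tert-butyldiphenylsilyl)oxy]-2-iodobut-2-ene | CC(C)(C)[Si](C)(C)OC/C=C(\I)CO[Si](c1ccccc1)(c1ccccc1)C(C)(C)C | intermediate
5 | methyl (2Z)-4-[(tert-butyldimethylsilyl)oxy]-2-{[(tert-butyldiphenylsilyl)oxy]methyl}but-2-enoate | COC(=O)/C(CO[Si](c1ccccc1)(c1ccccc1)C(C)(C)C)=C\CO[Si](C)(C)C(C)(C)C | intermediate
6 | (2Z)-4-[(tert-butyldimethylsilyl)oxy]-2-{[(tert-butyldiphenylsilyl)oxy]methyl}but-2-enoic acid (C3–C6 and C15) | OC(=O)/C(CO[Si](c1ccccc1)(c1ccccc1)C(C)(C)C)=C\CO[Si](C)(C)C(C)(C)C | intermediate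
7 | diethyl L-(+)-tartrate, diethyl (2R,3R)-2,3-dihydroxybutanedioate | CCOC(=O)[C@H](O)[C@@H](O)C(=O)OCC | starting material
8 | diethyl (4R,5R)-2,2-dibutyl-1,3,2-dioxastannolane-4,5-dicarboxylate | CCOC(=O)[C@@H]1O[Sn](CCCC)(CCCC)O[C@H]1C(=O)OCC | intermediate (not isolated)
9 | diethyl (2R,3R)-2-hydroxy-3-[(4-methoxybenzyl)oxy]butanedioate | CCOC(=O)[C@H](O)[C@@H](OCc1ccc(OC)cc1)C(=O)OCC | intermediate
10 | ethyl (2R,3S)-3,4-dihydroxy-2-[(4-methoxybenzyl)oxy]butanoate | OC[C@H](O)[C@@H](OCc1ccc(OC)cc1)C(=O)OCC | intermediate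
11 | ethyl (2R,3S)-3-hydroxy-2-[(4-methoxybenzyl)oxy]-4-[(triethylsilyl)oxy]butanoate | CC[Si](CC)(CC)OC[C@H](O)[C@@H](OCc1ccc(OC)cc1)C(=O)OCC | intermediate
12 | ethyl (2R,3S)-3-[(tert-butyldimethylsilyl)oxy]-2-[(4-methoxybenzyl)oxy]-4-[(triethylsilyl)oxy]butanoate | CC[Si](CC)(CC)OC[C@H](O[Si](C)(C)C(C)(C)C)[C@@H](OCc1ccc(OC)cc1)C(=O)OCC | intermediate
13 | (2R,3S)-3-[(tert-butyldimethylsilyl)oxy]-N-methoxy-2-[(4-methoxybenzyl)oxy]-N-methyl-4-[(triethylsilyl)oxy]butanamide | CC[Si](CC)(CC)OC[C@H](O[Si](C)(C)C(C)(C)C)[C@@H](OCc1ccc(OC)cc1)C(=O)N(C)OC | intermediate (not isolated)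
14 | (3R,4S)-4-[(tert-butyldimethylsilyl)oxy]-3-[(4-methoxybenzyl)oxy]-5-[(triethylsilyl)oxy]pentan-2-one (C7–C10 and C14) | CC[Si](CC)(CC)OC[C@H](O[Si](C)(C)C(C)(C)C)[C@@H](OCc1ccc(OC)cc1)C(C)=O | intermediate
15 | (3R,4R,5S)-5-[(tert-butyldimethylsilyl)oxy]-4-[(4-methoxybenzyl)oxy]-3-methyl-6-[(triethylsilyl)oxy]hex-1-yn-3-ol (C2≡C1–C10(OH)(CH3)–C9–C8–C7) | C#C[C@@](C)(O)[C@H](OCc1ccc(OC)cc1)[C@@H](O[Si](C)(C)C(C)(C)C)CO[Si](CC)(CC)CC | intermediate
16 | mixed anhydride of acid 6 with 2,4,6-trichlorobenzoic acid | O=C(OC(=O)c1c(Cl)cc(Cl)cc1Cl)/C(CO[Si](c1ccccc1)(c1ccccc1)C(C)(C)C)=C\CO[Si](C)(C)C(C)(C)C | intermediate (not isolated)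
17 | tertiary ester of 15 at O10 with acid 6; C8, C9, C10 as in 15; 4Z | C#C[C@@](C)(OC(=O)/C(CO[Si](c1ccccc1)(c1ccccc1)C(C)(C)C)=C\CO[Si](C)(C)C(C)(C)C)[C@H](OCc1ccc(OC)cc1)[C@@H](O[Si](C)(C)C(C)(C)C)CO[Si](CC)(CC)CC | intermediate
18 | C7 aldehyde of 17 | C#C[C@@](C)(OC(=O)/C(CO[Si](c1ccccc1)(c1ccccc1)C(C)(C)C)=C\CO[Si](C)(C)C(C)(C)C)[C@H](OCc1ccc(OC)cc1)[C@@H](O[Si](C)(C)C(C)(C)C)C=O | intermediate
19 | methyl acrylate | C=CC(=O)OC | starting material
20 | Baylis–Hillman adduct: C7 carbinol carrying C11(=C13H2)–C12O2Me; both C7 epimers | C#C[C@@](C)(OC(=O)/C(CO[Si](c1ccccc1)(c1ccccc1)C(C)(C)C)=C\CO[Si](C)(C)C(C)(C)C)[C@H](OCc1ccc(OC)cc1)[C@@H](O[Si](C)(C)C(C)(C)C)C(O)C(=C)C(=O)OC | intermediate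
21 | (Z)-allylic bromide, C13H2Br–C11(CO2Me)=C7H–C8 | C#C[C@@](C)(OC(=O)/C(CO[Si](c1ccccc1)(c1ccccc1)C(C)(C)C)=C\CO[Si](C)(C)C(C)(C)C)[C@H](OCc1ccc(OC)cc1)[C@@H](O[Si](C)(C)C(C)(C)C)/C=C(\CBr)C(=O)OC | intermediate
22 | C6 allylic alcohol of 21 | C#C[C@@](C)(OC(=O)/C(CO[Si](c1ccccc1)(c1ccccc1)C(C)(C)C)=C\CO)[C@H](OCc1ccc(OC)cc1)[C@@H](O[Si](C)(C)C(C)(C)C)/C=C(\CBr)C(=O)OC | intermediate
23 | Z-enal bromide, C6 aldehyde cis to the C3 ester | C#C[C@@](C)(OC(=O)/C(CO[Si](c1ccccc1)(c1ccccc1)C(C)(C)C)=C\C=O)[C@H](OCc1ccc(OC)cc1)[C@@H](O[Si](C)(C)C(C)(C)C)/C=C(\CBr)C(=O)OC | intermediate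
24 | nine-membered lactone hydroxy ester (6-OH; C7 carries C11(=CH2)CO2Me); C6–C10 as in 36 | CC(C)(C)[Si](C)(C)O[C@H]1[C@@H](C(=C)C(=O)OC)[C@H](O)/C=C(/CO[Si](c3ccccc3)(c3ccccc3)C(C)(C)C)C(=O)O[C@](C)(C#C)[C@@H]1OCc1ccc(OC)cc1 | intermediate (not isolated)
25 | nine-membered lactone trans-fused at C6/C7 to the α-methylene γ-lactone; C10 ethynyl and methyl; O8 TBS, O9 PMB, O15 TBDPS; 4Z; C6–C10 as in 36 | CC(C)(C)[Si](C)(C)O[C@H]1[C@H]2C(=C)C(=O)O[C@@H]2/C=C(/CO[Si](c3ccccc3)(c3ccccc3)C(C)(C)C)C(=O)O[C@](C)(C#C)[C@@H]1OCc1ccc(OC)cc1 | intermediate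
26 | bromoalkyne of 25 | CC(C)(C)[Si](C)(C)O[C@H]1[C@H]2C(=C)C(=O)O[C@@H]2/C=C(/CO[Si](c3ccccc3)(c3ccccc3)C(C)(C)C)C(=O)O[C@](C)(C#CBr)[C@@H]1OCc1ccc(OC)cc1 | intermediate
27 | bromomethyl ketone, C1(=O)–C2H2Br on C10 | CC(C)(C)[Si](C)(C)O[C@H]1[C@H]2C(=C)C(=O)O[C@@H]2/C=C(/CO[Si](c3ccccc3)(c3ccccc3)C(C)(C)C)C(=O)O[C@](C)(C(=O)CBr)[C@@H]1OCc1ccc(OC)cc1 | intermediate
28 | phosphonium bromide of 27 | CC(C)(C)[Si](C)(C)O[C@H]1[C@H]2C(=C)C(=O)O[C@@H]2/C=C(/CO[Si](c3ccccc3)(c3ccccc3)C(C)(C)C)C(=O)O[C@](C)(C(=O)C[P+](c4ccccc4)(c4ccccc4)c4ccccc4)[C@@H]1OCc1ccc(OC)cc1.[Br-] | intermediate (not isolated)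
29 | nine-membered lactone keto ylide, C1(=O)–C2H=PPh3 on C10; O8 TBS, O9 PMB, O15 TBDPS | CC(C)(C)[Si](C)(C)O[C@H]1[C@H]2C(=C)C(=O)O[C@@H]2/C=C(/CO[Si](c3ccccc3)(c3ccccc3)C(C)(C)C)C(=O)O[C@](C)(C(=O)C=P(c4ccccc4)(c4ccccc4)c4ccccc4)[C@@H]1OCc1ccc(OC)cc1 | intermediate
30 | protected furanone core: furanone O–C3=C2–C1(=O)–C10 bridging the ten-membered carbocycle; O8 TBS, O9 PMB, O15 TBDPS | CC(C)(C)[Si](C)(C)O[C@H]1[C@H]2C(=C)C(=O)O[C@@H]2/C=C(/CO[Si](c3ccccc3)(c3ccccc3)C(C)(C)C)C2=CC(=O)[C@@](C)(O2)[C@@H]1OCc1ccc(OC)cc1 | intermediate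
31 | C9 alcohol (O8 TBS, O15 TBDPS) | CC(C)(C)[Si](C)(C)O[C@H]1[C@H]2C(=C)C(=O)O[C@@H]2/C=C(/CO[Si](c3ccccc3)(c3ccccc3)C(C)(C)C)C2=CC(=O)[C@@](C)(O2)[C@@H]1O | intermediate
32 | angelic 2,4,6-trichlorobenzoic anhydride | C/C=C(/C)C(=O)OC(=O)c1c(Cl)cc(Cl)cc1Cl | intermediate (not isolated)
33 | C9 angelate (O8 TBS, O15 TBDPS) | CC(C)(C)[Si](C)(C)O[C@H]1[C@H]2C(=C)C(=O)O[C@@H]2/C=C(/CO[Si](c3ccccc3)(c3ccccc3)C(C)(C)C)C2=CC(=O)[C@@](C)(O2)[C@@H]1OC(=O)/C(C)=C\C | intermediate
34 | C8 alcohol (C9 angelate, O15 TBDPS) | O[C@H]1[C@H]2C(=C)C(=O)O[C@@H]2/C=C(/CO[Si](c3ccccc3)(c3ccccc3)C(C)(C)C)C2=CC(=O)[C@@](C)(O2)[C@@H]1OC(=O)/C(C)=C\C | intermediate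
35 | C8 methacrylate, C9 angelate, O15 TBDPS ether | C=C(C)C(=O)O[C@H]1[C@H]2C(=C)C(=O)O[C@@H]2/C=C(/CO[Si](c3ccccc3)(c3ccccc3)C(C)(C)C)C2=CC(=O)[C@@](C)(O2)[C@@H]1OC(=O)/C(C)=C\C | intermediate
36 | CNP0359568.2 (6R,7S,8S,9R,10S; 4Z) | C=C(C)C(=O)O[C@H]1[C@H]2C(=C)C(=O)O[C@@H]2/C=C(/CO)C2=CC(=O)[C@@](C)(O2)[C@@H]1OC(=O)/C(C)=C\C | target

**Step count and risks**

Total: 27 steps (5 to acid 6, 6 to alkynol 15, 16 from the union to 36). Longest linear sequence: 22 steps (steps 6–27, from 7).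

Most likely to fail:

1. Step 18. The strained nine-membered ring may close more slowly than intermolecular allylation. The Z-enal ester may be reduced or isomerised by divalent chromium before C–C bond formation. C6 may add to the other face of C7 or give the cis lactone. Fallback: reverse the order of the two ring-forming events, so that the allylation closes the ten-membered carbocycle, the ring size for which such closures are established in the germacranolide series. Setting out from 20, NBS with catalytic AgNO3 should give bromoalkyne F1 and gold-catalysed hydration bromoketone F2. PPh3 then gives phosphonium bromide F3 and aqueous Na2CO3 the keto ylide F4, which on heating in toluene should undergo the acyclic ester Wittig reaction to furanone F5. NBS/Me2S then gives allylic bromide F6, buffered HF·pyridine the C6 alcohol F7 and Dess–Martin oxidation the enal F8. CrCl2 under high dilution closes C6–C7 and the γ-lactone, and the route is rejoined at 30.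

2. Step 22. The lactone carbonyl is conjugated and shielded by the C10 substituents, so the stabilised ylide may fail to attack it; prolonged heating would then favour intermolecular reactions with the α-methylene lactone. Fallback: make the C2–C3 bond with an enolate. Setting out from 25, gold-catalysed hydration of the terminal alkyne gives methyl ketone F9. LiN(SiMe3)2 at −78 °C forms the C2 enolate, which attacks C3 and moves the acyl group from O10 to C2 (Baker–Venkataraman-type rearrangement), giving hydroxy diketone F10, already the ten-membered carbocycle. Acid-catalysed cyclodehydration (TsOH, benzene) closes the furanone and comes back at 30.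

3. Step 12. Acylation of the hindered tertiary alcohol may be slower than decay of the mixed anhydride (symmetrical anhydride, loss of the C6 silyl ether with butenolide formation). Fallback: acylate the alkoxide instead of the alcohol. Acid 6 is converted under neutral conditions with 1-chloro-N,N,2-trimethylprop-1-en-1-amine into acid chloride F11; 15 is deprotonated at oxygen with LiN(SiMe3)2 (1.0 equiv, THF, −78 °C) and combined with F11, returning to the route at 17.

**Further compounds**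

F1 | step 18 | bromoalkyne of Baylis–Hillman adduct 20 | BrC#C[C@@](C)(OC(=O)/C(CO[Si](c1ccccc1)(c1ccccc1)C(C)(C)C)=C\CO[Si](C)(C)C(C)(C)C)[C@H](OCc1ccc(OC)cc1)[C@@H](O[Si](C)(C)C(C)(C)C)C(O)C(=C)C(=O)OC
F2 | step 18 | acyclic α-acyloxy bromomethyl ketone | BrCC(=O)[C@@](C)(OC(=O)/C(CO[Si](c1ccccc1)(c1ccccc1)C(C)(C)C)=C\CO[Si](C)(C)C(C)(C)C)[C@H](OCc1ccc(OC)cc1)[C@@H](O[Si](C)(C)C(C)(C)C)C(O)C(=C)C(=O)OC
F3 | step 18 | phosphonium bromide of F2 | [Br-].O=C(C[P+](c1ccccc1)(c1ccccc1)c1ccccc1)[C@@](C)(OC(=O)/C(CO[Si](c1ccccc1)(c1ccccc1)C(C)(C)C)=C\CO[Si](C)(C)C(C)(C)C)[C@H](OCc1ccc(OC)cc1)[C@@H](O[Si](C)(C)C(C)(C)C)C(O)C(=C)C(=O)OC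
F4 | step 18 | acyclic keto ylide | O=C(C=P(c1ccccc1)(c1ccccc1)c1ccccc1)[C@@](C)(OC(=O)/C(CO[Si](c1ccccc1)(c1ccccc1)C(C)(C)C)=C\CO[Si](C)(C)C(C)(C)C)[C@H](OCc1ccc(OC)cc1)[C@@H](O[Si](C)(C)C(C)(C)C)C(O)C(=C)C(=O)OC
F5 | step 18 | furanone with open C6–C7 bond (Baylis–Hillman alcohol at C7; C6-O TBS) | O=C1C=C(/C(CO[Si](c2ccccc2)(c2ccccc2)C(C)(C)C)=C\CO[Si](C)(C)C(C)(C)C)O[C@@]1(C)[C@H](OCc1ccc(OC)cc1)[C@@H](O[Si](C)(C)C(C)(C)C)C(O)C(=C)C(=O)OC
F6 | step 18 | furanone (Z)-allylic bromide | O=C1C=C(/C(CO[Si](c2ccccc2)(c2ccccc2)C(C)(C)C)=C\CO[Si](C)(C)C(C)(C)C)O[C@@]1(C)[C@H](OCc1ccc(OC)cc1)[C@@H](O[Si](C)(C)C(C)(C)C)/C=C(\CBr)C(=O)OC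
F7 | step 18 | furanone C6 alcohol | O=C1C=C(/C(CO[Si](c2ccccc2)(c2ccccc2)C(C)(C)C)=C\CO)O[C@@]1(C)[C@H](OCc1ccc(OC)cc1)[C@@H](O[Si](C)(C)C(C)(C)C)/C=C(\CBr)C(=O)OC
F8 | step 18 | furanone Z-enal bromide | O=C1C=C(/C(CO[Si](c2ccccc2)(c2ccccc2)C(C)(C)C)=C\C=O)O[C@@]1(C)[C@H](OCc1ccc(OC)cc1)[C@@H](O[Si](C)(C)C(C)(C)C)/C=C(\CBr)C(=O)OC
F9 | step 22 | nine-membered lactone methyl ketone (C10 acetyl) | CC(C)(C)[Si](C)(C)O[C@H]1[C@H]2C(=C)C(=O)O[C@@H]2/C=C(/CO[Si](c3ccccc3)(c3ccccc3)C(C)(C)C)C(=O)O[C@](C)(C(C)=O)[C@@H]1OCc1ccc(OC)cc1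
F10 | step 22 | ten-membered 1,3-diketone with free C10 hydroxyl | CC(C)(C)[Si](C)(C)O[C@H]1[C@H]2C(=C)C(=O)O[C@@H]2/C=C(/CO[Si](c3ccccc3)(c3ccccc3)C(C)(C)C)C(=O)CC(=O)[C@@](C)(O)[C@@H]1OCc1ccc(OC)cc1
F11 | step 12 | acid chloride of 6 | ClC(=O)/C(CO[Si](c1ccccc1)(c1ccccc1)C(C)(C)C)=C\CO[Si](C)(C)C(C)(C)C
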